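The solubility of the target, 49 mM, is lower than the 0.40 M of solid substrate charged, so in this flask I expect solid product to crystallise and to hold c(target) at that solubility while it stands.

solid substrate 0.40 M; reagent 4.00 equiv; time 2.5 min

    solid substrate ⇌ dissolved substrate, rate k1*(cs1 - [dissolved substrate]) while solid is left; crystals form when [dissolved substrate] > cs1 (cs1 = 0.15 M, k1 = 0.0907 /s)
    dissolved substrate + reagent → target (k2 = 0.119 /M/s)
    reagent → side product (k3 = 0.00156 /s)
    solid product ⇌ target, rate k4*(cs4 - [target]) while solid is left; crystals form when [target] > cs4 (cs4 = 49 mM, k4 = 3.22 /s)
    target ⇌ isomer of the product (K5 = 0.30, k5 = 0.00481 /s)

* how much target and solid product together there is at 2.5 min, in percent of the solid substrate charged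
* the change that raises the amount of target and solid product together at 2.5 min, in percent of the solid substrate charged most ("none" if none brings more than 2 percentage points) (Thursday's / Saturday's / Monday's / Friday's / none)
* amount of target and solid product together at 2.5 min, in percent of the solid substrate charged, after Friday's

- Thursday's: doubling the dissolution coefficient of step 1, all else as stated
- Saturday's: doubling the solubility in step 4, all else as stated
- Monday's: doubling the dissolution coefficient of step 4, all else as stated
- Friday's: doubling the amount of reagent, all else as stated

- target is meant together with its solid product
- solid, in amounts per volume of the solution: solid substrate, solid product
- at the start none of the solid substrate is in solution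
- run time (flask): 2.5 min

I count turnovers in a small table of three rows: each row is a clock, with its half-life and the number of those half-lives that fit into 2.5 min.

The first row is dissolved substrate used by the reagent, pseudo-first-order with the reagent as charged: 0.061 min, so 41.0 turns. Dissolving can supply 510% of the charge in that time, so I take the substrate as converted by the end.

The second row is the reagent's own decay: 7.4 min, so 0.338 turns, fewer than one, and I expect the reagent to last.

The third row is the isomer. With c(target) held at 49 mM, the isomer climbs towards the equilibrium constant 0.30 times that solubility, which is 3.67% of the charge. Its half-life under that hold is 0.721 min, so 3.47 turns fit, and the run is longer than this clock.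

The ceiling times the part filled after those turns gives 3.34%; that product is the isomer toll, the number I carry. So I reckon y at 96.7%, and the same after Friday's. Thursday's, Monday's and Friday's do not appear in the toll, while Saturday's doubles it, so I choose none.

The forecast gives 96.7%, none and 96.7%, holding that “the only loss at 2.5 min is the isomer”.

The simulation gives 96.7%, none and 96.7%, so the forecast holds. The isomer reads 3.33% at 2.50 min against my toll of 3.34%, and Saturday's costs 3.3 percentage points. One reason y stands so high is the low solubility of the target: the same run without it gives y of 78.8% against 96.7%.

The neighbour flask with 0.16 M of solid substrate keeps the same ceiling in concentration over a smaller charge, so its toll is 8.36% and I expect y at 91.6%. It gives 91.7%, with isomer at 8.25% and solid product at 61.1% still standing.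

Its constants belong to no real substance; the flask was simulated.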